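The synthesis rests on cutting the three 4-hydroxybenzyl groups at C2, C4 and C6 of ring A (C1 bears the ethylene bridge) between each CH2 and its phenol ring. These carbons are exactly the ring positions activated by the oxygens at C3 and C5, so the precursor is a methyl 3-arylpropanoate whose ring carries CH2Br at C2, C4 and C6 and OMe at C3 and C5. One palladium-catalysed operation couples all three benzylic bromides with three equivalents of 4-(benzyloxy)phenylboronic acid, forming three CH2–aryl bonds and fixing each phenol oxygen para to its CH2. The propanoate carboxyl then leaves in a nickel-catalysed decarboxylative arylation that attaches ring B; hydrogenolysis and one thiolate demethylation finish the target.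

Key step: step 3

Assumption: 4-(benzyloxy)phenylmagnesium bromide is taken as a purchasable THF solution (otherwise made from 1-(benzyloxy)-4-bromobenzene and Mg) and is counted as a starting material.

Step 1
Reactants: 1 3-(3,5-dimethoxyphenyl)propanoic acid
Product: 2 methyl 3-(3,5-dimethoxyphenyl)propanoate
Conditions: MeOH, H2SO4 (cat.), reflux
Reagents that add atoms: methanol, CO
Why: Fischer esterification of an unhindered aliphatic acid in excess methanol should be clean, and the methyl ester keeps the carboxyl group from trapping a neighbouring benzylic bromide in steps 2 and 3.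

Step 2
Reactants: 2 methyl 3-(3,5-dimethoxyphenyl)propanoate
Product: 3 methyl 3-[2,4,6-tris(bromomethyl)-3,5-dimethoxyphenyl]propanoate
Conditions: (CH2O)n (6 equiv), 33% HBr in AcOH, AcOH, 50–60 °C
Reagents that add atoms: paraformaldehyde (formaldehyde unit), C=O; hydrogen bromide, Br
Why: Blanc-type bromomethylation is an electrophilic aromatic substitution, and since C2, C4 and C6 are each ortho or para to both methoxy groups while a CH2Br group deactivates the ring only weakly, all three free positions should be substituted with excess formaldehyde and HBr, in analogy to the threefold bromomethylation of mesitylene and of 1,3,5-trimethoxybenzene.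

Step 3
Reactants: 3 methyl 3-[2,4,6-tris(bromomethyl)-3,5-dimethoxyphenyl]propanoate; 4 4-(benzyloxy)phenylboronic acid (three equivalents)
Product: 5 methyl 3-[2,4,6-tris(4-benzyloxybenzyl)-3,5-dimethoxyphenyl]propanoate
Conditions: 4 (4.5 equiv), Pd(PPh3)4 (10 mol%), K3PO4 (anhydrous, finely ground, 9 equiv), toluene, 90 °C, Ar
Reagents that add atoms: 4-(benzyloxy)phenylboronic acid (second and third equivalents of compound 4), OB(O)c1ccc(OCc2ccccc2)cc1.OB(O)c1ccc(OCc2ccccc2)cc1
Why: Phosphine loss from Pd(PPh3)4 gives the active zerovalent palladium species, which undergoes SN2-type oxidative addition at a benzylic C–Br bond to give a benzyl complex of divalent palladium; transmetalation from the phosphate-activated arylboronate and reductive elimination then release the diarylmethane and regenerate the catalyst, and the cycle runs once at each of the three CH2Br groups, so that three molecules of 4 each deliver one 4-(benzyloxy)phenyl group in place of a bromine. The closest known reaction type is the Suzuki–Miyaura coupling of benzylic bromides with arylboronic acids to give diarylmethanes. No ring is closed and no stereocentre is created. The step needs chemoselectivity for cross-coupling over solvolysis, reductive homocoupling and ester cleavage, which anhydrous K3PO4 in toluene and an excess of 4 should provide, helped by the substrate itself: ring A is fully substituted, so the labile bromides cannot alkylate it, and a benzylpalladium species has no β-hydrogen to lose. It also needs each phenol oxygen para to its CH2, which is certain because the new bond forms at the boron-bearing carbon of 4. The three CH2Br groups are mutually meta and their carbons project away from the ring, so one coupling should not block the next.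

Step 4
Reactants: 5 methyl 3-[2,4,6-tris(4-benzyloxybenzyl)-3,5-dimethoxyphenyl]propanoate
Product: 6 3-[2,4,6-tris(4-benzyloxybenzyl)-3,5-dimethoxyphenyl]propanoic acid
Conditions: LiOH·H2O, THF/MeOH/H2O, 40 °C; then 1 M HCl
Reagents that add atoms: lithium hydroxide (its oxygen replaces the methoxy oxygen), [Li+].[OH-]
Why: Saponification of an unhindered primary-alkyl methyl ester with hydroxide should be straightforward, and the aryl benzyl and aryl methyl ethers are inert to aqueous base.

Step 5
Reactants: 6 3-[2,4,6-tris(4-benzyloxybenzyl)-3,5-dimethoxyphenyl]propanoic acid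
Product: 7 1,3-dioxoisoindolin-2-yl 3-[2,4,6-tris(4-benzyloxybenzyl)-3,5-dimethoxyphenyl]propanoate (N-hydroxyphthalimide ester)
Conditions: N-hydroxyphthalimide, DIC, DMAP (cat.), CH2Cl2, rt
Reagents that add atoms: N-hydroxyphthalimide, O=C1N(O)C(=O)c2ccccc12
Why: Carbodiimide-mediated (Steglich-type) esterification of the acid with N-hydroxyphthalimide should give the redox-active ester, which is stable to chromatography, and nothing else in 6 is nucleophilic or acidic.

Step 6
Reactants: 8 2-bromo-4-hydroxybenzaldehyde
Product: 9 4-(benzyloxy)-2-bromobenzaldehyde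
Conditions: BnBr, K2CO3, DMF, rt
Reagents that add atoms: benzyl bromide, BrCc1ccccc1
Why: Williamson ether synthesis on a phenol made acidic by the para formyl group should proceed cleanly with K2CO3, and the benzyl ether matches the protecting groups of ring A so that one hydrogenolysis later frees all phenols.

Step 7
Reactants: 9 4-(benzyloxy)-2-bromobenzaldehyde; 10 4-(benzyloxy)phenylmagnesium bromide
Product: 11 [4-(benzyloxy)-2-bromophenyl][4-(benzyloxy)phenyl]methanol (racemic)
Conditions: 10 (1.2 equiv), THF, 0 °C; then sat. aq NH4Cl
Reagents that add atoms: none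
Why: Grignard addition to an aromatic aldehyde is fast at 0 °C, where the aryl bromide does not undergo halogen–magnesium exchange; the new carbinol stereocentre forms as a racemate, which is of no consequence because step 8 removes it.

Step 8
Reactants: 11 [4-(benzyloxy)-2-bromophenyl][4-(benzyloxy)phenyl]methanol
Product: 12 4-(benzyloxy)-1-[4-(benzyloxy)benzyl]-2-bromobenzene
Conditions: Et3SiH (3 equiv), TFA (10 equiv), CH2Cl2, 0 °C
Reagents that add atoms: none
Why: Ionic hydrogenation (acid ionises the carbinol to a benzhydryl cation stabilised by two para alkoxy groups, which takes hydride from Et3SiH) should give the diarylmethane while the aryl bromide and the aryl benzyl ethers survive brief exposure to cold TFA.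

Step 9
Reactants: 7 N-hydroxyphthalimide ester of acid 6; 12 4-(benzyloxy)-1-[4-(benzyloxy)benzyl]-2-bromobenzene
Product: 13 4-(benzyloxy)-1-[4-(benzyloxy)benzyl]-2-{2-[2,4,6-tris(4-benzyloxybenzyl)-3,5-dimethoxyphenyl]ethyl}benzene
Conditions: 12 (2 equiv), NiBr2(dme) (20 mol%), 4,4'-di-tert-butyl-2,2'-bipyridine (20 mol%), Zn dust (3 equiv), DMA/THF, 30 °C, slow addition of 7
Reagents that add atoms: none
Why: Nickel-catalysed reductive cross-electrophile coupling (decarboxylative arylation of a redox-active ester) is known for primary N-acyloxyphthalimides and aryl halides: single-electron reduction of 7 releases CO2 and the primary 2-arylethyl radical, which is captured by the arylnickel species formed from 12 before reductive elimination forges the CH2–aryl bond, and slow addition of 7 to an excess of 12 should keep radical formation in step with the slower oxidative addition of the ortho-substituted bromide.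

Step 10
Reactants: 13 penta-O-benzyl di-O-methyl bibenzyl
Product: 14 4-(4-hydroxybenzyl)-3-{2-[2,4,6-tris(4-hydroxybenzyl)-3,5-dimethoxyphenyl]ethyl}phenol
Conditions: H2 (1 atm), 10% Pd/C, THF/MeOH, rt
Reagents that add atoms: none
Why: Catalytic hydrogenolysis over palladium should cleave all five aryl benzyl ethers, whereas the diarylmethane C–C bonds, the bibenzyl bridge and the aryl methyl ethers are not touched under one atmosphere of hydrogen at room temperature.

Step 11
Reactants: 14 4-(4-hydroxybenzyl)-3-{2-[2,4,6-tris(4-hydroxybenzyl)-3,5-dimethoxyphenyl]ethyl}phenol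
Product: 15 Bleochrin B, 2,4,6-tris(4-hydroxybenzyl)-3-{2-[5-hydroxy-2-(4-hydroxybenzyl)phenyl]ethyl}-5-methoxyphenol
Conditions: NaSEt (15 equiv), DMF, 130 °C, Ar; then 1 M HCl
Reagents that add atoms: none
Why: Thiolate demethylation is an SN2 attack of ethanethiolate on an O-methyl carbon, it should stop after one cleavage because the resulting ring A phenoxide makes the second aryloxide a much poorer leaving group, and since the C3 and C5 methoxy groups of 14 are equivalent by symmetry either cleavage gives the target.

Compound list
1 | 3-(3,5-dimethoxyphenyl)propanoic acid | O=C(O)CCc1cc(OC)cc(OC)c1 | starting material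
2 | methyl 3-(3,5-dimethoxyphenyl)propanoate | COC(=O)CCc1cc(OC)cc(OC)c1 | intermediate
3 | methyl 3-[2,4,6-tris(bromomethyl)-3,5-dimethoxyphenyl]propanoate | COc1c(CBr)c(OC)c(CBr)c(CCC(=O)OC)c1CBr | intermediate
4 | 4-(benzyloxy)phenylboronic acid | OB(O)c1ccc(OCc2ccccc2)cc1 | starting material
5 | methyl 3-[2,4,6-tris(4-benzyloxybenzyl)-3,5-dimethoxyphenyl]propanoate | COc1c(Cc2ccc(OCc3ccccc3)cc2)c(OC)c(Cc2ccc(OCc3ccccc3)cc2)c(CCC(=O)OC)c1Cc1ccc(OCc2ccccc2)cc1 | intermediate
6 | 3-[2,4,6-tris(4-benzyloxybenzyl)-3,5-dimethoxyphenyl]propanoic acid | COc1c(Cc2ccc(OCc3ccccc3)cc2)c(OC)c(Cc2ccc(OCc3ccccc3)cc2)c(CCC(=O)O)c1Cc1ccc(OCc2ccccc2)cc1 | intermediate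
7 | 1,3-dioxoisoindolin-2-yl 3-[2,4,6-tris(4-benzyloxybenzyl)-3,5-dimethoxyphenyl]propanoate | COc1c(Cc2ccc(OCc3ccccc3)cc2)c(OC)c(Cc2ccc(OCc3ccccc3)cc2)c(CCC(=O)ON2C(=O)c3ccccc3C2=O)c1Cc1ccc(OCc2ccccc2)cc1 | intermediate
8 | 2-bromo-4-hydroxybenzaldehyde | O=Cc1ccc(O)cc1Br | starting material
9 | 4-(benzyloxy)-2-bromobenzaldehyde | O=Cc1ccc(OCc2ccccc2)cc1Br | intermediate
10 | 4-(benzyloxy)phenylmagnesium bromide | Br[Mg]c1ccc(OCc2ccccc2)cc1 | starting material
11 | [4-(benzyloxy)-2-bromophenyl][4-(benzyloxy)phenyl]methanol (racemic) | OC(c1ccc(OCc2ccccc2)cc1)c1ccc(OCc2ccccc2)cc1Br | intermediate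
12 | 4-(benzyloxy)-1-[4-(benzyloxy)benzyl]-2-bromobenzene | Brc1cc(OCc2ccccc2)ccc1Cc1ccc(OCc2ccccc2)cc1 | intermediate
13 | 4-(benzyloxy)-1-[4-(benzyloxy)benzyl]-2-{2-[2,4,6-tris(4-benzyloxybenzyl)-3,5-dimethoxyphenyl]ethyl}benzene | COc1c(Cc2ccc(OCc3ccccc3)cc2)c(OC)c(Cc2ccc(OCc3ccccc3)cc2)c(CCc2cc(OCc3ccccc3)ccc2Cc2ccc(OCc3ccccc3)cc2)c1Cc1ccc(OCc2ccccc2)cc1 | intermediate
14 | 4-(4-hydroxybenzyl)-3-{2-[2,4,6-tris(4-hydroxybenzyl)-3,5-dimethoxyphenyl]ethyl}phenol | COc1c(Cc2ccc(O)cc2)c(OC)c(Cc2ccc(O)cc2)c(CCc2cc(O)ccc2Cc2ccc(O)cc2)c1Cc1ccc(O)cc1 | intermediate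
15 | Bleochrin B, 2,4,6-tris(4-hydroxybenzyl)-3-{2-[5-hydroxy-2-(4-hydroxybenzyl)phenyl]ethyl}-5-methoxyphenol | COc1c(Cc2ccc(O)cc2)c(O)c(Cc2ccc(O)cc2)c(CCc2cc(O)ccc2Cc2ccc(O)cc2)c1Cc1ccc(O)cc1 | target

Total step count: 11.
Longest linear sequence: 8 steps (steps 1, 2, 3, 4, 5, 9, 10, 11); the ring B branch (steps 6, 7, 8) joins at step 9.

Steps most likely to fail

Step 3. The triple coupling may stop after one or two aryl transfers, or the electron-rich benzylic bromides may be consumed by hydrolysis or by reductive homocoupling before transmetalation. The fallback sets out from compound 2 and moves the bond formation to the ring A–CH2 bonds in a threefold Friedel–Crafts benzylation with purchased 4-(benzyloxy)benzyl alcohol (3.5 equiv, Bi(OTf)3 5 mol%, MeNO2/CH2Cl2, rt). The benzylic cation already carries its oxygen para, and C2, C4 and C6 of 2 are the only free, doubly activated positions. The product is compound 5, where the route is rejoined; no compound outside the compound list is made (F0).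

Step 9. Reduction and decarboxylation of the redox-active ester may outrun oxidative addition of the ortho-substituted, electron-rich aryl bromide, so that the alkyl radical is lost to hydrogen abstraction or dimerisation. The fallback sets out from compound 12 and turns the aryl partner into a nucleophile. Bromine–lithium exchange (n-BuLi, THF, −78 °C) should give {5-(benzyloxy)-2-[4-(benzyloxy)benzyl]phenyl}lithium F1, which ZnCl2 converts into {5-(benzyloxy)-2-[4-(benzyloxy)benzyl]phenyl}zinc chloride F2. Nickel-catalysed decarboxylative Negishi-type coupling of F2 (3 equiv) with redox-active ester 7 (NiCl2(dme), 4,4'-di-tert-butyl-2,2'-bipyridine, THF/DMF, rt) comes back to the route at compound 13.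

Step 2. Partly bromomethylated intermediates may alkylate unreacted arene to give diarylmethane oligomers, the third substitution may stall, or the methyl ester may be cleaved by HBr. The fallback sets out from compound 2 and avoids benzylic bromides altogether. Exhaustive ring bromination (NBS 3.3 equiv, MeCN, 50 °C) should give methyl 3-(2,4,6-tribromo-3,5-dimethoxyphenyl)propanoate F3. A threefold Negishi coupling then follows with [4-(benzyloxy)benzyl]zinc chloride F4 (from purchased 4-(benzyloxy)benzyl chloride, Zn dust and LiCl in THF), using Pd(OAc)2 and SPhos in THF at 60 °C. This bypasses compound 3 and comes back to the route at compound 5.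

Further compounds
F0 | step 3 | none | none
F1 | step 9 | {5-(benzyloxy)-2-[4-(benzyloxy)benzyl]phenyl}lithium | [Li]c1cc(OCc2ccccc2)ccc1Cc1ccc(OCc2ccccc2)cc1
F2 | step 9 | {5-(benzyloxy)-2-[4-(benzyloxy)benzyl]phenyl}zinc chloride | Cl[Zn]c1cc(OCc2ccccc2)ccc1Cc1ccc(OCc2ccccc2)cc1
F3 | step 2 | methyl 3-(2,4,6-tribromo-3,5-dimethoxyphenyl)propanoate | COC(=O)CCc1c(Br)c(OC)c(Br)c(OC)c1Br
F4 | step 2 | [4-(benzyloxy)benzyl]zinc chloride | Cl[Zn]Cc1ccc(OCc2ccccc2)cc1
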